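**Strategy.** The route rests on opening the 14-membered carbocycle at C12=C13, the E-trisubstituted alkene that flanks C11, the allylic carbon of the 1,2-dioxane ring (C8–O–O–C11). Read as an alkyne next to a C11 hydroxyl, this site is formed by ring-closing alkyne metathesis, which closes the macrocycle in one operation. The C11 oxygen then steers a trans-hydrostannation and methyl coupling that place the methyl on C12 and fix the E geometry. The precursor is an open-chain diyne: a cis-fused (1S,2S) α-methylene-γ-lactone bearing a but-2-ynyl group on C1 and, on C2, an E,E-diene chain ending in an 11R silyl-protected, methyl-capped propargylic alcohol. Epoxide and peroxide are installed only after ring closure.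

Key step: step 13

Assumption: cembrane numbering is used (C1 ring-fusion CH, C2 lactone OCH, C7 CHOAc, C8 and C11 peroxide carbons); C11 is carried as the 11R alcohol, which cannot attack C8 of the 7S,8S-epoxide without forming a trans-bridged oxolane, and it is inverted when the peroxide ring closes.

**Route**

Step 1
Reactants: 1 pent-3-yn-1-ol
Product: 2 pent-3-ynal
Conditions: Dess–Martin periodinane, CH2Cl2, 0 °C → rt; short filtration, used at once as a solution
Reagents that add atoms: none
Why: Dess–Martin oxidation is neutral and fast, so the β,γ-alkynyl aldehyde should form without base-induced isomerisation to the allenal.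

Step 2
Reactants: 2 pent-3-ynal; 3 methyl propiolate
Product: 5 methyl 3-hydroxy-2-methylidenehept-5-ynoate (racemic), via vinylalane 4 (not isolated)
Conditions: i-Bu2AlH, N-methylmorpholine N-oxide, THF, 0 °C; then 2, 0 °C → rt; aqueous Rochelle salt
Reagents that add atoms: none
Why: Hydroalumination of the propiolate gives the α-aluminated acrylate, which adds to the aldehyde (vinylalumination, a Morita–Baylis–Hillman-type result without amine base); the racemic carbinol centre is erased in step 4.

Step 3
Reactants: 5 methyl 3-hydroxy-2-methylidenehept-5-ynoate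
Product: 6 methyl 3-acetoxy-2-methylidenehept-5-ynoate (racemic)
Conditions: AcCl, pyridine, CH2Cl2, 0 °C
Reagents that add atoms: acetyl chloride, CC(Cl)=O
Why: Simple O-acylation of the secondary allylic alcohol, run without a nucleophilic amine catalyst so that the acetate is not transposed to the primary position.

Step 4
Reactants: 6 methyl 3-acetoxy-2-methylidenehept-5-ynoate
Product: 7 methyl (2E)-2-[(4,4,5,5-tetramethyl-1,3,2-dioxaborolan-2-yl)methyl]hept-2-en-5-ynoate
Conditions: B2pin2, CuCl (cat.), LiCl, KOAc, DMF, rt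
Reagents that add atoms: bis(pinacolato)diboron, CC1(C)OB(OC1(C)C)B1OC(C)(C)C(C)(C)O1
Why: Copper-catalysed SN2′ borylation (Hosomi–Miyaura type) adds boron to the acrylate CH2 and expels acetate, giving the trisubstituted alkene with the but-2-ynyl group trans to the ester and cis to CH2B, the geometry favoured for ester-derived allylic acetates of this kind.

Step 5
Reactants: 8 geranyl acetate
Product: 9 (2E,6E)-8-hydroxy-3,7-dimethylocta-2,6-dien-1-yl acetate
Conditions: SeO2 (cat.), t-BuOOH, salicylic acid (cat.), CH2Cl2, rt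
Reagents that add atoms: tert-butyl hydroperoxide, CC(C)(C)OO
Why: Riley allylic oxidation (ene reaction, then [2,3]-shift) attacks the E-methyl of the electron-rich terminal alkene and gives the E-allylic alcohol, while the other alkene is deactivated by the allylic acetate.

Step 6
Reactants: 9 (2E,6E)-8-hydroxy-3,7-dimethylocta-2,6-dien-1-yl acetate
Product: 10 (2E,6E)-8-bromo-3,7-dimethylocta-2,6-dien-1-yl acetate
Conditions: CBr4, PPh3, CH2Cl2, 0 °C
Reagents that add atoms: carbon tetrabromide, BrC(Br)(Br)Br
Why: The Appel reaction converts the primary allylic alcohol to the bromide under neutral conditions that should leave the acetate and both E-alkenes untouched.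

Step 7
Reactants: 10 (2E,6E)-8-bromo-3,7-dimethylocta-2,6-dien-1-yl acetate; 11 N-methoxy-N-methylacetamide
Product: 13 (2E,6E)-10-[methoxy(methyl)amino]-3,7-dimethyl-10-oxodeca-2,6-dien-1-yl acetate, via lithium enolate 12 (not isolated)
Conditions: LDA, THF, −78 °C; then 10, −78 → −40 °C
Reagents that add atoms: none
Why: SN2 alkylation of the amide enolate by the primary allylic bromide adds C10 and C11 and should outpace acyl transfer to the acetate at low temperature; any acetate lost here is removed in step 8 in any case.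

Step 8
Reactants: 13 (2E,6E)-10-[methoxy(methyl)amino]-3,7-dimethyl-10-oxodeca-2,6-dien-1-yl acetate; 14 prop-1-ynylmagnesium bromide
Product: 15 (7E,11E)-13-hydroxy-7,11-dimethyltrideca-7,11-dien-2-yn-4-one
Conditions: 14 (4 equiv), THF, 0 °C → rt; aq. NH4Cl
Reagents that add atoms: none
Why: The Weinreb amide stops at the chelated tetrahedral adduct and gives the ynone only on work-up, while the excess Grignard reagent cleaves the acetate by addition to its carbonyl, so ketone synthesis and O-deprotection occur in one operation.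

Step 9
Reactants: 15 (7E,11E)-13-hydroxy-7,11-dimethyltrideca-7,11-dien-2-yn-4-one
Product: 16 (2E,6E,10R)-3,7-dimethyltrideca-2,6-dien-11-yne-1,10-diol
Conditions: RuCl[(R,R)-TsDPEN](p-cymene) (2 mol%), i-PrOH, rt
Reagents that add atoms: none
Why: Noyori asymmetric transfer hydrogenation of an alkynyl ketone, in which the alkynyl group takes the place of the aryl group in the CH/π-organised transition state, so the (R,R)-catalyst should set the R carbinol (cembrane C11) without touching alkenes or alkyne.

Step 10
Reactants: 16 (2E,6E,10R)-3,7-dimethyltrideca-2,6-dien-11-yne-1,10-diol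
Product: 17 (2E,6E,10R)-10-hydroxy-3,7-dimethyltrideca-2,6-dien-11-ynal
Conditions: TEMPO (10 mol%), PhI(OAc)2, CH2Cl2, rt
Reagents that add atoms: none
Why: Oxoammonium oxidation is strongly selective for the primary allylic alcohol over the secondary propargylic one and should give the E-enal without alkene isomerisation.

Step 11
Reactants: 17 (2E,6E,10R)-10-hydroxy-3,7-dimethyltrideca-2,6-dien-11-ynal
Product: 18 (2E,6E,10R)-3,7-dimethyl-10-(triethylsilyloxy)trideca-2,6-dien-11-ynal
Conditions: Et3SiCl, imidazole, CH2Cl2, 0 °C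
Reagents that add atoms: chlorotriethylsilane, CC[Si](Cl)(CC)CC
Why: Standard silylation masks the propargylic hydroxyl, which would otherwise poison the alkyne metathesis catalyst, as a group that fluoride removes later.

Step 12
Reactants: 18 (2E,6E,10R)-3,7-dimethyl-10-(triethylsilyloxy)trideca-2,6-dien-11-ynal; 7 methyl (2E)-2-[(4,4,5,5-tetramethyl-1,3,2-dioxaborolan-2-yl)methyl]hept-2-en-5-ynoate
Product: 20 (4S,5S)-4-(but-2-yn-1-yl)-5-[(1E,5E,9R)-2,6-dimethyl-9-(triethylsilyloxy)dodeca-1,5-dien-10-yn-1-yl]-3-methylideneoxolan-2-one, via borate ester 19 (not isolated)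
Conditions: (R)-TRIP phosphoric acid (10 mol%), 4 Å MS, toluene, −20 °C → rt; then PPTS (cat.), CH2Cl2, rt
Reagents that add atoms: none
Why: Chiral phosphoric acid-catalysed allylboration through a closed chair transition state: the but-2-ynyl group cis to CH2B sits axial and gives the syn adduct (hence the cis lactone, C1 S), the (R)-acid directs attack on the Re face of the enal (C2 S), and the adduct lactonises with loss of methanol.

Step 13
Reactants: 20 (4S,5S)-4-(but-2-yn-1-yl)-5-[(1E,5E,9R)-2,6-dimethyl-9-(triethylsilyloxy)dodeca-1,5-dien-10-yn-1-yl]-3-methylideneoxolan-2-one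
Product: 21 (1S,2S,3E,7E,11R)-11-(triethylsilyloxy)-20-norcembra-3,7,15(17)-trien-12-yn-16,2-olide (14-membered cycloalkyne)
Conditions: Mo(≡CC6H4OMe-4)(OSiPh3)3 (15 mol%), 5 Å MS, toluene (2 mM), rt → 50 °C
Reagents that add atoms: none
Why: The molybdenum alkylidyne adds across the less hindered C13 alkyne in a [2+2] sense, cycloreversion of the molybdacyclobutadiene expels but-2-yne, and the substrate-bound alkylidyne then engages the propargylic C11–C12 alkyne intramolecularly to release the cycloalkyne and a propagating alkylidyne. The closest known reaction type is ring-closing alkyne metathesis of methyl-capped diynes to macrocyclic cycloalkynes with triarylsilanolate molybdenum alkylidynes. The 14-membered carbocycle is closed by intramolecular metathesis through the new C12≡C13 bond, and a ring of this size accommodates the linear C11–C12≡C13–C14 unit without strain. No stereocentre is formed: C1, C2 and C11 are spectators and alkene geometry is deferred to the hydrometalation. The step needs cyclisation to outrun acyclic oligomerisation and needs the catalyst to ignore the alkenes, the silyl ether and the methylene lactone; high dilution and trapping of but-2-yne by 5 Å molecular sieves secure the former, the alkyne-selective silanolate ligand sphere the latter. The absence of protic, epoxide and peroxide groups at this stage keeps the catalyst alive.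

Step 14
Reactants: 21 (1S,2S,3E,7E,11R)-11-(triethylsilyloxy)-20-norcembra-3,7,15(17)-trien-12-yn-16,2-olide
Product: 22 (1S,2S,3E,7S,8S,11R)-7,8-epoxy-11-(triethylsilyloxy)-20-norcembra-3,15(17)-dien-12-yn-16,2-olide
Conditions: ent-Shi ketone (L-fructose-derived, 30 mol%), KHSO5 (as 2KHSO5·KHSO4·K2SO4), K2CO3, Bu4NHSO4 (cat.), Na2B4O7 buffer, MeCN–CH2(OMe)2–H2O, 0 °C
Reagents that add atoms: potassium peroxymonosulfate, [K+].[O-]S(=O)(=O)OO
Why: Shi asymmetric epoxidation by a chiral dioxirane through a spiro transition state, where the L-fructose-derived ketone should give the 7S,8S epoxide of the E-trisubstituted alkene; C7=C8 is the only electron-rich alkene, since C3=C4 is deactivated by the allylic lactone oxygen and the acrylate and alkyne are inert to dioxiranes.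

Step 15
Reactants: 22 (1S,2S,3E,7S,8S,11R)-7,8-epoxy-11-(triethylsilyloxy)-20-norcembra-3,15(17)-dien-12-yn-16,2-olide
Product: 23 (1S,2S,3E,7S,8S,11R)-7,8-epoxy-11-hydroxy-20-norcembra-3,15(17)-dien-12-yn-16,2-olide
Conditions: Bu4NF, AcOH, THF, 0 °C
Reagents that add atoms: none
Why: Buffered fluoride cleaves the silyl ether without harming the epoxide or the methylene lactone, and the freed 11R hydroxyl cannot reach the back side of C8, so no transannular oxolane should form.

Step 16
Reactants: 23 (1S,2S,3E,7S,8S,11R)-7,8-epoxy-11-hydroxy-20-norcembra-3,15(17)-dien-12-yn-16,2-olide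
Product: 24 (1S,2S,3E,7S,8S,11R,12Z)-7,8-epoxy-11-hydroxy-12-(tributylstannyl)-20-norcembra-3,12,15(17)-trien-16,2-olide
Conditions: [Cp*RuCl]4 (2.5 mol%), Bu3SnH, CH2Cl2, rt
Reagents that add atoms: tributyltin hydride, CCCC[SnH](CCCC)CCCC
Why: Hydroxyl-directed trans-hydrostannation: hydrogen bonding of the C11 hydroxyl to the chloride ligand on ruthenium delivers tin to the proximal carbon C12 and hydrogen trans to it at C13, which gives the E-configured ring alkene.

Step 17
Reactants: 24 (1S,2S,3E,7S,8S,11R,12Z)-7,8-epoxy-11-hydroxy-12-(tributylstannyl)-20-norcembra-3,12,15(17)-trien-16,2-olide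
Product: 25 (1S,2S,3E,7S,8S,11R,12E)-7,8-epoxy-11-hydroxycembra-3,12,15(17)-trien-16,2-olide
Conditions: MeI, Pd(PPh3)4 (10 mol%), copper thiophene-2-carboxylate Cu(O2CC4H3S), [Bu4N][Ph2PO2], DMF, rt
Reagents that add atoms: iodomethane, CI
Why: Copper-promoted Stille-type methylation replaces tin by methyl with retention of alkene geometry under base-free conditions, the phosphinate scavenging the tin residue, so the E-C12(Me)=C13 alkene is fixed.

Step 18
Reactants: 25 (1S,2S,3E,7S,8S,11R,12E)-7,8-epoxy-11-hydroxycembra-3,12,15(17)-trien-16,2-olide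
Product: 26 (1S,2S,3E,7S,8R,11R,12E)-8-hydroperoxy-7,11-dihydroxycembra-3,12,15(17)-trien-16,2-olide
Conditions: H2O2 (dried ethereal solution), H3PMo12O40 (5 mol%), Et2O, 0 °C → rt
Reagents that add atoms: hydrogen peroxide, OO
Why: Acid-catalysed perhydrolysis of the trisubstituted epoxide, in which H2O2 attacks the tertiary carbon C8 with inversion (C8 becomes R, C7 keeps its oxygen and stays S), while the 11R hydroxyl is geometrically unable to compete for C8.

Step 19
Reactants: 26 (1S,2S,3E,7S,8R,11R,12E)-8-hydroperoxy-7,11-dihydroxycembra-3,12,15(17)-trien-16,2-olide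
Product: 27 (1S,2S,3E,7S,8R,11S,12E)-8,11-epidioxy-7-hydroxycembra-3,12,15(17)-trien-16,2-olide
Conditions: camphorsulfonic acid (20 mol%), 4 Å MS, CH2Cl2 (5 mM), 0 °C → rt
Reagents that add atoms: none
Why: Proposed new method: protonation of the C11 allylic hydroxyl and loss of water should give the C11–C12–C13 2-methylallyl cation, which the C8 hydroperoxide captures at C11 in a 6-exo sense (attack at C13 would need an 8-membered ring); the ten-atom bridge C12…C7 can span the new 1,2-dioxane only in the cis sense, so C11 should end up S whichever face ionises and the E-C12=C13 geometry is kept; the closest known reactions are the acid-catalysed cyclodehydration of hydroperoxy alcohols to 1,2-dioxanes and the acid-catalysed perhydrolysis of allylic alcohols (SN1 peroxide formation).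

Step 20
Reactants: 27 (1S,2S,3E,7S,8R,11S,12E)-8,11-epidioxy-7-hydroxycembra-3,12,15(17)-trien-16,2-olide
Product: 28 (1S,2S,3E,7S,8R,11S,12E)-7-acetoxy-8,11-epidioxycembra-3,12,15(17)-trien-16,2-olide (CNP0238885.7)
Conditions: Ac2O, Et3N, DMAP (cat.), CH2Cl2, 0 °C
Reagents that add atoms: acetic anhydride, CC(=O)OC(C)=O
Why: DMAP-catalysed acylation of the only free hydroxyl (C7) is mild enough to leave the dialkyl peroxide and the methylene lactone intact.

**Compound list**

1 | pent-3-yn-1-ol | CC#CCCO | starting material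
2 | pent-3-ynal | CC#CCC=O | intermediate
3 | methyl propiolate | C#CC(=O)OC | starting material
4 | methyl 2-(diisobutylalumanyl)prop-2-enoate (vinylalane, not isolated) | C=C(C(=O)OC)[Al](CC(C)C)CC(C)C | intermediate
5 | methyl 3-hydroxy-2-methylidenehept-5-ynoate (racemic) | CC#CCC(O)C(=C)C(=O)OC | intermediate
6 | methyl 3-acetoxy-2-methylidenehept-5-ynoate (racemic) | CC#CCC(OC(C)=O)C(=C)C(=O)OC | intermediate
7 | methyl (2E)-2-[(4,4,5,5-tetramethyl-1,3,2-dioxaborolan-2-yl)methyl]hept-2-en-5-ynoate | CC#CC/C=C(/C(=O)OC)CB1OC(C)(C)C(C)(C)O1 | intermediate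
8 | geranyl acetate | CC(C)=CCC/C(C)=C/COC(C)=O | starting material
9 | (2E,6E)-8-hydroxy-3,7-dimethylocta-2,6-dien-1-yl acetate | CC(=O)OC/C=C(\C)CC/C=C(\C)CO | intermediate
10 | (2E,6E)-8-bromo-3,7-dimethylocta-2,6-dien-1-yl acetate | CC(=O)OC/C=C(\C)CC/C=C(\C)CBr | intermediate
11 | N-methoxy-N-methylacetamide | CC(=O)N(C)OC | starting material
12 | lithium enolate of N-methoxy-N-methylacetamide (not isolated) | C=C(O[Li])N(C)OC | intermediate
13 | (2E,6E)-10-[methoxy(methyl)amino]-3,7-dimethyl-10-oxodeca-2,6-dien-1-yl acetate | CC(=O)OC/C=C(\C)CC/C=C(\C)CCC(=O)N(C)OC | intermediate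
14 | prop-1-ynylmagnesium bromide | CC#C[Mg]Br | starting material
15 | (7E,11E)-13-hydroxy-7,11-dimethyltrideca-7,11-dien-2-yn-4-one | OC/C=C(\C)CC/C=C(\C)CCC(=O)C#CC | intermediate
16 | (2E,6E,10R)-3,7-dimethyltrideca-2,6-dien-11-yne-1,10-diol | OC/C=C(\C)CC/C=C(\C)CC[C@@H](O)C#CC | intermediate
17 | (2E,6E,10R)-10-hydroxy-3,7-dimethyltrideca-2,6-dien-11-ynal | O=C/C=C(\C)CC/C=C(\C)CC[C@@H](O)C#CC | intermediate
18 | (2E,6E,10R)-3,7-dimethyl-10-(triethylsilyloxy)trideca-2,6-dien-11-ynal | O=C/C=C(\C)CC/C=C(\C)CC[C@@H](O[Si](CC)(CC)CC)C#CC | intermediate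
19 | methyl (3S,4S,5E,9E,13R)-3-(but-2-yn-1-yl)-6,10-dimethyl-2-methylidene-4-[(4,4,5,5-tetramethyl-1,3,2-dioxaborolan-2-yl)oxy]-13-(triethylsilyloxy)hexadeca-5,9-dien-14-ynoate (syn adduct, not isolated) | COC(=O)C(=C)[C@H](CC#CC)[C@@H](OB1OC(C)(C)C(C)(C)O1)/C=C(\C)CC/C=C(\C)CC[C@@H](O[Si](CC)(CC)CC)C#CC | intermediate
20 | (4S,5S)-4-(but-2-yn-1-yl)-5-[(1E,5E,9R)-2,6-dimethyl-9-(triethylsilyloxy)dodeca-1,5-dien-10-yn-1-yl]-3-methylideneoxolan-2-one (diyne, precursor of the key step) | C=C1C(=O)O[C@@H](/C=C(\C)CC/C=C(\C)CC[C@@H](O[Si](CC)(CC)CC)C#CC)[C@H]1CC#CC | intermediate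
21 | (1S,2S,3E,7E,11R)-11-(triethylsilyloxy)-20-norcembra-3,7,15(17)-trien-12-yn-16,2-olide (product of the key step) | C=C1C(=O)O[C@H]2/C=C(\C)CC/C=C(\C)CC[C@@H](O[Si](CC)(CC)CC)C#CC[C@@H]12 | intermediate
22 | (1S,2S,3E,7S,8S,11R)-7,8-epoxy-11-(triethylsilyloxy)-20-norcembra-3,15(17)-dien-12-yn-16,2-olide | C=C1C(=O)O[C@H]2/C=C(\C)CC[C@@H]3O[C@@]3(C)CC[C@@H](O[Si](CC)(CC)CC)C#CC[C@@H]12 | intermediate
23 | (1S,2S,3E,7S,8S,11R)-7,8-epoxy-11-hydroxy-20-norcembra-3,15(17)-dien-12-yn-16,2-olide | C=C1C(=O)O[C@H]2/C=C(\C)CC[C@@H]3O[C@@]3(C)CC[C@@H](O)C#CC[C@@H]12 | intermediate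
24 | (1S,2S,3E,7S,8S,11R,12Z)-7,8-epoxy-11-hydroxy-12-(tributylstannyl)-20-norcembra-3,12,15(17)-trien-16,2-olide | C=C1C(=O)O[C@H]2/C=C(\C)CC[C@@H]3O[C@@]3(C)CC[C@@H](O)/C([Sn](CCCC)(CCCC)CCCC)=C/C[C@@H]12 | intermediate
25 | (1S,2S,3E,7S,8S,11R,12E)-7,8-epoxy-11-hydroxycembra-3,12,15(17)-trien-16,2-olide | C=C1C(=O)O[C@H]2/C=C(\C)CC[C@@H]3O[C@@]3(C)CC[C@@H](O)/C(C)=C/C[C@@H]12 | intermediate
26 | (1S,2S,3E,7S,8R,11R,12E)-8-hydroperoxy-7,11-dihydroxycembra-3,12,15(17)-trien-16,2-olide | C=C1C(=O)O[C@H]2/C=C(\C)CC[C@H](O)[C@@](OO)(C)CC[C@@H](O)/C(C)=C/C[C@@H]12 | intermediate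
27 | (1S,2S,3E,7S,8R,11S,12E)-8,11-epidioxy-7-hydroxycembra-3,12,15(17)-trien-16,2-olide | C=C1C(=O)O[C@H]2/C=C(\C)CC[C@H](O)[C@@]3(C)CC[C@H](OO3)/C(C)=C/C[C@@H]12 | intermediate
28 | (1S,2S,3E,7S,8R,11S,12E)-7-acetoxy-8,11-epidioxycembra-3,12,15(17)-trien-16,2-olide (CNP0238885.7) | C=C1C(=O)O[C@H]2/C=C(\C)CC[C@H](OC(C)=O)[C@@]3(C)CC[C@H](OO3)/C(C)=C/C[C@@H]12 | target

**Totals**

Total step count: 20.
Longest linear sequence: 16 steps (geranyl acetate 8 to target 28, steps 5–20); the boronate 7 is made in a 4-step side branch (steps 1–4).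

**Steps most likely to fail**

1. Step 19 (peroxide ring closure). The C7 hydroxyl may compete with the hydroperoxide for the allyl cation and close an oxane instead; the acid may also cause loss of H2O2 from C8 or elimination to a diene. The fallback uses halophilic instead of protic activation and sets out from 25. Treatment with MsCl and Et3N in CH2Cl2 at −20 °C, then LiCl in THF, should give the (11S)-11-chloro-7,8-epoxide F1 by SN2 displacement. Perhydrolysis of F1 under the conditions of step 18 should give the chloro hydroperoxide F2. Silver-assisted cyclisation of F2 with Ag2O in CH2Cl2 in the dark is the classical closure of halo hydroperoxides to cyclic peroxides: the more acidic hydroperoxide is metalated in preference to the alcohol, and the ionised allylic centre is captured under the same cis-bridging constraint. It returns to the route at 27.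

2. Step 12 (asymmetric allylboration and lactonisation). The ester-deactivated allylboronate may react too slowly under the chiral acid, so that the uncatalysed background path erodes the enantioselectivity; acid-promoted lactonisation could also be sluggish. The fallback replaces catalyst control by a covalently bound auxiliary and sets out from 2. Propiolic acid is esterified with 8-phenylmenthol (enantiomer chosen for the configuration of 20; DCC, DMAP) to 8-phenylmenthyl propiolate F3. Vinylalumination with 2 as in step 2 gives the hydroxy ester F4, acetylation as in step 3 gives the acetate F5, and copper-catalysed borylation as in step 4 gives the auxiliary-bearing allylboronate F6. Thermal or Sc(OTf)3-catalysed allylboration of 18 with F6 should give the syn borate F7 through the same chair transition state, with the π-face set by the aryl-shielded ester. F7 lactonises with loss of the auxiliary and returns to the route at 20.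

3. Step 14 (epoxidation of the macrocycle). The ring may present its own preferred alkene face to the dioxirane and override reagent control, or C3=C4 may be epoxidised competitively. The fallback moves the epoxidation before ring closure and sets out from 20. Shi epoxidation of the open-chain diyne under the conditions of step 14, where no ring bias exists, should give the 7S,8S-epoxy diyne F8. Ring-closing alkyne metathesis of F8 under the conditions of step 13 then returns to the route at 22; this relies on the silanolate molybdenum alkylidyne tolerating the epoxide.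

**Further compounds**

F1 | step 19 | (1S,2S,3E,7S,8S,11S,12E)-11-chloro-7,8-epoxycembra-3,12,15(17)-trien-16,2-olide | C=C1C(=O)O[C@H]2/C=C(\C)CC[C@@H]3O[C@@]3(C)CC[C@H](Cl)/C(C)=C/C[C@@H]12
F2 | step 19 | (1S,2S,3E,7S,8R,11S,12E)-11-chloro-8-hydroperoxy-7-hydroxycembra-3,12,15(17)-trien-16,2-olide | C=C1C(=O)O[C@H]2/C=C(\C)CC[C@H](O)[C@@](OO)(C)CC[C@H](Cl)/C(C)=C/C[C@@H]12
F3 | step 12 | 8-phenylmenthyl propiolate (one enantiomer; the SMILES of F3–F7 omit the stereocentres of the auxiliary) | CC1CCC(C(C1)OC(=O)C#C)C(C)(C)c1ccccc1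
F4 | step 12 | 8-phenylmenthyl 3-hydroxy-2-methylidenehept-5-ynoate (carbinol epimers) | CC1CCC(C(C1)OC(=O)C(=C)C(O)CC#CC)C(C)(C)c1ccccc1
F5 | step 12 | 8-phenylmenthyl 3-acetoxy-2-methylidenehept-5-ynoate (carbinol epimers) | CC1CCC(C(C1)OC(=O)C(=C)C(OC(C)=O)CC#CC)C(C)(C)c1ccccc1
F6 | step 12 | 8-phenylmenthyl (2E)-2-[(4,4,5,5-tetramethyl-1,3,2-dioxaborolan-2-yl)methyl]hept-2-en-5-ynoate | CC1CCC(C(C1)OC(=O)/C(CB2OC(C)(C)C(C)(C)O2)=C/CC#CC)C(C)(C)c1ccccc1
F7 | step 12 | 8-phenylmenthyl (3S,4S,5E,9E,13R)-3-(but-2-yn-1-yl)-6,10-dimethyl-2-methylidene-4-[(4,4,5,5-tetramethyl-1,3,2-dioxaborolan-2-yl)oxy]-13-(triethylsilyloxy)hexadeca-5,9-dien-14-ynoate | CC1CCC(C(C1)OC(=O)C(=C)[C@H](CC#CC)[C@@H](OB2OC(C)(C)C(C)(C)O2)/C=C(\C)CC/C=C(\C)CC[C@@H](O[Si](CC)(CC)CC)C#CC)C(C)(C)c1ccccc1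
F8 | step 14 | (4S,5S)-4-(but-2-yn-1-yl)-5-[(1E,5S,6S,9R)-5,6-epoxy-2,6-dimethyl-9-(triethylsilyloxy)dodec-1-en-10-yn-1-yl]-3-methylideneoxolan-2-one | C=C1C(=O)O[C@@H](/C=C(\C)CC[C@@H]2O[C@@]2(C)CC[C@@H](O[Si](CC)(CC)CC)C#CC)[C@H]1CC#CC
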